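**Strategy**

Numbering the carbocycle C1 (CH bearing the side chain), C2 (CMe2), C3–C5 (CH2) and C6 (carbinol carbon), the route rests on closing the C3–C4 bond. The precursor is an acyclic diene with the C1 stereocentre in place, a vinyl group on quaternary C2 and an allyl group on a C6 carbinol. Ring-closing metathesis forms C3=C4; a ruthenium hydride then walks this alkene, which quaternary C2 blocks on one side, into the C6 carbinol, so one operation delivers the saturated ring with a C6 ketone. That ketone later accepts the hydroxymethyl carbon trans to the side chain; the chromene follows by asymmetric allylic etherification and a second metathesis.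

Key step: step 4

Remark: compounds 5 and 6 are mixtures of epimers at the carbinol carbon, which becomes the planar ketone carbon in 7.

Assumption: in step 9 the ligand enantiomer is taken to be the one that gives the S-configured ether from the E-carbonate.

**Route**

Step 1
Reactants: 1 methyl 3,3-dimethylpent-4-enoate
Product: 2 3,3-dimethylpent-4-enal
Conditions: i-Bu2AlH (1.05 equiv), CH2Cl2, −78 °C; MeOH, then aq. potassium sodium tartrate
Reagents that add atoms: none
Why: Partial ester reduction with diisobutylaluminium hydride stops at the aldehyde because the aluminium hemiacetal is stable at −78 °C, and the isolated vinyl group is inert.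

Step 2
Reactants: 2 3,3-dimethylpent-4-enal; 3 methyl vinyl ketone (1.5 equiv)
Product: 4 (2S)-2-(2-methylbut-3-en-2-yl)-5-oxohexanal
Conditions: (S)-2-(methoxydiphenylmethyl)pyrrolidine (10 mol%), ethyl 3,4-dihydroxybenzoate (20 mol%), neat, 4 °C
Reagents that add atoms: none
Why: Enamine-catalysed asymmetric Michael addition of an aldehyde to an enone, in which the E-anti enamine is shielded on one face by the diphenylmethoxymethyl group so that the enone adds to the open face and sets C1 as S.

Step 3
Reactants: 4 (2S)-2-(2-methylbut-3-en-2-yl)-5-oxohexanal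
Product: 5 (5S)-6-hydroxy-5-(2-methylbut-3-en-2-yl)non-8-en-2-one (both carbinol epimers)
Conditions: allylB(pin) (1.3 equiv), toluene, 23→40 °C; aq. NH4Cl work-up
Reagents that add atoms: allylboronic acid pinacol ester, C=CCB1OC(C)(C)C(C)(C)O1
Why: Uncatalysed allylboration through a closed six-membered transition state is fast for aldehydes and negligible for ketones, so only the formyl group reacts, and the configuration of the new carbinol is irrelevant because it becomes a ketone in step 4.

Step 4
Reactants: 5 (5S)-6-hydroxy-5-(2-methylbut-3-en-2-yl)non-8-en-2-one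
Product: 7 (2S)-3,3-dimethyl-2-(3-oxobutyl)cyclohexan-1-one, via cyclohexenol 6 (not isolated)
Conditions: second-generation Grubbs catalyst (3 mol%), toluene, 50 °C; then RuHCl(CO)(PPh3)3 (5 mol%), 100 °C
Reagents that add atoms: none
Why: The ruthenium alkylidene loads at the unhindered allyl terminus, adds across the vinyl group on quaternary C2 by [2+2] cycloaddition and cycloreversion, and releases ethylene, so C3 and C4 are joined as a ring alkene; this is a ring-closing olefin metathesis of a 1,7-diene to a six-membered carbocycle, helped by the gem-dimethyl group. The ruthenium hydride added afterwards moves the alkene by reversible hydrometalation and beta-hydride elimination, and since C2 bears no hydrogen the only path is C3=C4 to C4=C5 to the C5=C6 enol, whose tautomerisation to the C6 ketone is irreversible. The closest known reaction types are tandem metathesis–isomerisation and the metal-hydride isomerisation of unsaturated alcohols to ketones. No stereocentre is created: the carbinol carbon of mixed configuration becomes the ketone, and the C1 centre from step 2 is preserved because the metal walk is stopped by C2 on one side and ends at C5=C6 on the other, under neutral conditions. The step needs the metathesis to finish before any isomerisation (otherwise the allyl group would become propenyl and a five-membered ring would close), which sequential addition of the hydride secures, and it needs the side-chain methyl ketone to stay untouched, which holds because any hydrogen transfer between carbinol and ketone still ends at the same saturated diketone.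

Step 5
Reactants: 7 (2S)-3,3-dimethyl-2-(3-oxobutyl)cyclohexan-1-one
Product: 8 ethyl (2E)-5-[(1S)-2,2-dimethyl-6-oxocyclohexyl]-3-methylpent-2-enoate
Conditions: (EtO)2P(O)CH2CO2Et (1.4 equiv), NaH (1.3 equiv), THF, 0→45 °C; Z isomer removed by chromatography
Reagents that add atoms: triethyl phosphonoacetate, CCOC(=O)CP(=O)(OCC)OCC
Why: Horner–Wadsworth–Emmons olefination selects the unhindered methyl ketone over the ring ketone flanked by tertiary C1 and quaternary C2, and the stabilised phosphonate anion favours the E-trisubstituted enoate without enolising C1.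

Step 6
Reactants: 8 ethyl (2E)-5-[(1S)-2,2-dimethyl-6-oxocyclohexyl]-3-methylpent-2-enoate
Product: 9 ethyl (2E)-5-[(3R,4S)-5,5-dimethyl-1-oxaspiro[2.5]octan-4-yl]-3-methylpent-2-enoate
Conditions: Me3S+ I− (1.5 equiv), KN(SiMe3)2 (1.4 equiv), THF, −10→23 °C
Reagents that add atoms: trimethylsulfonium iodide, C[S+](C)C.[I-]
Why: Corey–Chaykovsky epoxidation, in which the sulfonium methylide adds irreversibly to the ring ketone from the equatorial direction because the axial methyl on C2 blocks the axial path, placing the new CH2 trans and the oxygen cis to the C1 side chain (C6 = R), while the beta,beta-disubstituted enoate is a poor acceptor.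

Step 7
Reactants: 9 ethyl (2E)-5-[(3R,4S)-5,5-dimethyl-1-oxaspiro[2.5]octan-4-yl]-3-methylpent-2-enoate
Product: 10 (2E)-5-[(3R,4S)-5,5-dimethyl-1-oxaspiro[2.5]octan-4-yl]-3-methylpent-2-en-1-ol
Conditions: i-Bu2AlH (2.3 equiv), CH2Cl2, −78 °C; aq. potassium sodium tartrate
Reagents that add atoms: none
Why: 1,2-Reduction of the conjugated ester to the allylic alcohol with diisobutylaluminium hydride at low temperature, where the hindered spiro-epoxide is not opened and the alkene geometry is kept.

Step 8
Reactants: 10 (2E)-5-[(3R,4S)-5,5-dimethyl-1-oxaspiro[2.5]octan-4-yl]-3-methylpent-2-en-1-ol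
Product: 11 (2E)-5-[(3R,4S)-5,5-dimethyl-1-oxaspiro[2.5]octan-4-yl]-3-methylpent-2-en-1-yl methyl carbonate
Conditions: ClCO2Me (1.5 equiv), pyridine, CH2Cl2, 0 °C
Reagents that add atoms: methyl chloroformate, COC(=O)Cl
Why: O-Acylation of the only hydroxyl group gives the allylic carbonate that serves as leaving group for palladium allyl chemistry.

Step 9
Reactants: 11 the allylic methyl carbonate; 12 2,6-dihydroxy-4-methylbenzaldehyde (2.5 equiv)
Product: 13 2-hydroxy-6-({(3S)-5-[(3R,4S)-5,5-dimethyl-1-oxaspiro[2.5]octan-4-yl]-3-methylpent-1-en-3-yl}oxy)-4-methylbenzaldehyde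
Conditions: Pd2(dba)3·CHCl3 (2.5 mol%), the appropriate enantiomer of trans-N,N'-bis(2-diphenylphosphinobenzoyl)cyclohexane-1,2-diamine (7.5 mol%), CH2Cl2 (0.05 M), 23 °C
Reagents that add atoms: none
Why: Palladium-catalysed asymmetric allylic etherification (Tsuji–Trost reaction), in which ionisation of the E-carbonate gives a 1,1-disubstituted pi-allyl palladium complex and the acidic phenol attacks its more substituted terminus inside the chiral ligand pocket, so the ligand sets the tertiary ether centre as S, while the excess of the symmetric diphenol limits double alkylation.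

Step 10
Reactants: 13 the aryl ether aldehyde
Product: 14 2-ethenyl-3-({(3S)-5-[(3R,4S)-5,5-dimethyl-1-oxaspiro[2.5]octan-4-yl]-3-methylpent-1-en-3-yl}oxy)-5-methylphenol
Conditions: Ph3PCH3Br (3.2 equiv), KOtBu (3.0 equiv), THF, 0→23 °C
Reagents that add atoms: methyltriphenylphosphonium bromide, C[P+](c1ccccc1)(c1ccccc1)c1ccccc1.[Br-]
Why: Wittig methylenation of the aryl aldehyde with excess ylide, one equivalent of which is consumed by the phenol, under conditions where the epoxide and the tertiary allyl ether are inert.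

Step 11
Reactants: 14 the styrene
Product: 15 (2S)-2-{2-[(3R,4S)-5,5-dimethyl-1-oxaspiro[2.5]octan-4-yl]ethyl}-2,7-dimethyl-2H-chromen-5-ol
Conditions: second-generation Grubbs catalyst (5 mol%), CH2Cl2, 40 °C
Reagents that add atoms: none
Why: Ring-closing metathesis of the styrene with the vinyl group on the ether carbon closes the pyran ring of the 2H-chromene with loss of ethylene and does not touch the quaternary ether centre.

Step 12
Reactants: 15 the chromene epoxide
Product: 16 (2S)-2-{2-[(1S,2R)-2-hydroxy-2-(hydroxymethyl)-6,6-dimethylcyclohexyl]ethyl}-2,7-dimethyl-2H-chromen-5-ol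
Conditions: KOH (2 M aq.), DMSO, 90 °C, exclusion of light; aq. NH4Cl work-up
Reagents that add atoms: water, O (delivered as hydroxide from potassium hydroxide, [K+].[OH-])
Why: Hydroxide opens the spiro-epoxide by SN2 attack at its unsubstituted CH2, so the C6–O bond and its R configuration are retained, and the phenoxide and the chromene tolerate base.

**Compound list**

1 | methyl 3,3-dimethylpent-4-enoate | COC(=O)CC(C)(C)C=C | starting material
2 | 3,3-dimethylpent-4-enal | O=CCC(C)(C)C=C | intermediate
3 | methyl vinyl ketone | CC(=O)C=C | starting material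
4 | (2S)-2-(2-methylbut-3-en-2-yl)-5-oxohexanal | O=C[C@@H](CCC(C)=O)C(C)(C)C=C | intermediate
5 | (5S)-6-hydroxy-5-(2-methylbut-3-en-2-yl)non-8-en-2-one (both carbinol epimers) | C=CCC(O)[C@@H](CCC(C)=O)C(C)(C)C=C | intermediate
6 | 4-[(1S)-2-hydroxy-6,6-dimethylcyclohex-4-en-1-yl]butan-2-one (both carbinol epimers, not isolated) | CC(=O)CC[C@H]1C(C)(C)C=CCC1O | intermediate
7 | (2S)-3,3-dimethyl-2-(3-oxobutyl)cyclohexan-1-one | CC(=O)CC[C@H]1C(C)(C)CCCC1=O | intermediate
8 | ethyl (2E)-5-[(1S)-2,2-dimethyl-6-oxocyclohexyl]-3-methylpent-2-enoate | CCOC(=O)/C=C(\C)CC[C@H]1C(C)(C)CCCC1=O | intermediate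
9 | ethyl (2E)-5-[(3R,4S)-5,5-dimethyl-1-oxaspiro[2.5]octan-4-yl]-3-methylpent-2-enoate | CCOC(=O)/C=C(\C)CC[C@H]1C(C)(C)CCC[C@]12CO2 | intermediate
10 | (2E)-5-[(3R,4S)-5,5-dimethyl-1-oxaspiro[2.5]octan-4-yl]-3-methylpent-2-en-1-ol | OC/C=C(\C)CC[C@H]1C(C)(C)CCC[C@]12CO2 | intermediate
11 | (2E)-5-[(3R,4S)-5,5-dimethyl-1-oxaspiro[2.5]octan-4-yl]-3-methylpent-2-en-1-yl methyl carbonate | COC(=O)OC/C=C(\C)CC[C@H]1C(C)(C)CCC[C@]12CO2 | intermediate
12 | 2,6-dihydroxy-4-methylbenzaldehyde | Cc1cc(O)c(C=O)c(O)c1 | starting material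
13 | 2-hydroxy-6-({(3S)-5-[(3R,4S)-5,5-dimethyl-1-oxaspiro[2.5]octan-4-yl]-3-methylpent-1-en-3-yl}oxy)-4-methylbenzaldehyde | Cc1cc(O)c(C=O)c(c1)O[C@@](C)(CC[C@H]1C(C)(C)CCC[C@]12CO2)C=C | intermediate
14 | 2-ethenyl-3-({(3S)-5-[(3R,4S)-5,5-dimethyl-1-oxaspiro[2.5]octan-4-yl]-3-methylpent-1-en-3-yl}oxy)-5-methylphenol | Cc1cc(O)c(C=C)c(c1)O[C@@](C)(CC[C@H]1C(C)(C)CCC[C@]12CO2)C=C | intermediate
15 | (2S)-2-{2-[(3R,4S)-5,5-dimethyl-1-oxaspiro[2.5]octan-4-yl]ethyl}-2,7-dimethyl-2H-chromen-5-ol | Cc1cc(O)c2c(c1)O[C@@](C)(CC[C@H]1C(C)(C)CCC[C@]13CO3)C=C2 | intermediate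
16 | (2S)-2-{2-[(1S,2R)-2-hydroxy-2-(hydroxymethyl)-6,6-dimethylcyclohexyl]ethyl}-2,7-dimethyl-2H-chromen-5-ol | Cc1cc(O)c2c(c1)O[C@@](C)(CC[C@H]1C(C)(C)CCC[C@]1(O)CO)C=C2 | target

**Step count and risks**

Total steps: 12. Longest linear sequence: 12 steps, from 1 to 16; 3 and 12 enter as commercial partners.

Steps most likely to fail:

Step 9. The phenoxide may attack the unsubstituted allyl terminus, the two faces of the pi-allyl complex may be poorly discriminated, or the product may re-ionise and equilibrate to the linear ether. The fallback makes the tertiary C–O bond by reagent-controlled epoxidation instead of at palladium. Setting out from 10, Sharpless asymmetric epoxidation (Ti(OiPr)4, L-(+)-diethyl tartrate, t-BuOOH, 4 Å sieves, CH2Cl2, −20 °C) should give the (2S,3S)-epoxy alcohol F1. Iodination (PPh3, I2, imidazole) gives the epoxy iodide F2, and zinc dust in ethanol opens it reductively to the (S)-tertiary allylic alcohol F3 without touching the C–O bond of the stereocentre. Its potassium alkoxide (KN(SiMe3)2, THF, 0 °C) displaces one fluoride of 2,6-difluoro-4-methylbenzaldehyde to give the fluoro aryl ether F4. The second fluoride is exchanged for hydroxyl with 2-(methylsulfonyl)ethanol and NaH in DMF, which returns to the route at 13.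

Step 4. The alkene walk may stall at the allylic alcohol, or the hydride may be diverted into hydrogen transfer with the side-chain ketone, leaving mixtures. The fallback separates ring closure from the redox adjustment. From 5 the metathesis is run alone and the cyclohexenol 6 is isolated, hydrogenated (H2, Pd/C, EtOAc) to the saturated hydroxy ketone F5 and oxidised with Dess–Martin periodinane, which returns at 7.

Step 12. SN2 attack at the neopentyl-like epoxide CH2 may be slow, and long heating of the chromene invites electrocyclic ring-opening and loss of configuration at the ether carbon. The fallback opens the epoxide before the arene is present. From 10, KOH in DMSO/water at 110 °C should give the triol F6, and 2,2-dimethoxypropane with pyridinium p-toluenesulfonate protects the 1,2-diol as the acetonide F7. The conditions of steps 8 to 11 then lead through the carbonate F8, the aryl ether aldehyde F9, the styrene F10 and the chromene acetonide F11. Aqueous acetic acid at 40 °C removes the acetonide and returns at 16.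

Further compounds
F1 | step 9 | {(2S,3S)-3-{2-[(3R,4S)-5,5-dimethyl-1-oxaspiro[2.5]octan-4-yl]ethyl}-3-methyloxiran-2-yl}methanol | OC[C@@H]1O[C@@]1(C)CC[C@H]2C(C)(C)CCC[C@]23CO3
F2 | step 9 | (3R,4S)-4-{2-[(2S,3R)-3-(iodomethyl)-2-methyloxiran-2-yl]ethyl}-5,5-dimethyl-1-oxaspiro[2.5]octane | IC[C@@H]1O[C@@]1(C)CC[C@H]2C(C)(C)CCC[C@]23CO3
F3 | step 9 | (3S)-5-[(3R,4S)-5,5-dimethyl-1-oxaspiro[2.5]octan-4-yl]-3-methylpent-1-en-3-ol | O[C@@](C)(CC[C@H]1C(C)(C)CCC[C@]12CO2)C=C
F4 | step 9 | 2-fluoro-6-({(3S)-5-[(3R,4S)-5,5-dimethyl-1-oxaspiro[2.5]octan-4-yl]-3-methylpent-1-en-3-yl}oxy)-4-methylbenzaldehyde | Cc1cc(F)c(C=O)c(c1)O[C@@](C)(CC[C@H]1C(C)(C)CCC[C@]12CO2)C=C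
F5 | step 4 | 4-[(1S)-2-hydroxy-6,6-dimethylcyclohexyl]butan-2-one (both carbinol epimers) | CC(=O)CC[C@H]1C(C)(C)CCCC1O
F6 | step 12 | (1R,2S)-1-(hydroxymethyl)-2-[(3E)-5-hydroxy-3-methylpent-3-en-1-yl]-3,3-dimethylcyclohexan-1-ol | OC/C=C(\C)CC[C@H]1C(C)(C)CCC[C@]1(O)CO
F7 | step 12 | (2E)-3-methyl-5-[(5R,6S)-2,2,7,7-tetramethyl-1,3-dioxaspiro[4.5]decan-6-yl]pent-2-en-1-ol | OC/C=C(\C)CC[C@H]1C(C)(C)CCC[C@]12COC(C)(C)O2
F8 | step 12 | methyl (2E)-3-methyl-5-[(5R,6S)-2,2,7,7-tetramethyl-1,3-dioxaspiro[4.5]decan-6-yl]pent-2-en-1-yl carbonate | COC(=O)OC/C=C(\C)CC[C@H]1C(C)(C)CCC[C@]12COC(C)(C)O2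
F9 | step 12 | 2-hydroxy-4-methyl-6-({(3S)-3-methyl-5-[(5R,6S)-2,2,7,7-tetramethyl-1,3-dioxaspiro[4.5]decan-6-yl]pent-1-en-3-yl}oxy)benzaldehyde | Cc1cc(O)c(C=O)c(c1)O[C@@](C)(CC[C@H]1C(C)(C)CCC[C@]12COC(C)(C)O2)C=C
F10 | step 12 | 2-ethenyl-5-methyl-3-({(3S)-3-methyl-5-[(5R,6S)-2,2,7,7-tetramethyl-1,3-dioxaspiro[4.5]decan-6-yl]pent-1-en-3-yl}oxy)phenol | Cc1cc(O)c(C=C)c(c1)O[C@@](C)(CC[C@H]1C(C)(C)CCC[C@]12COC(C)(C)O2)C=C
F11 | step 12 | (2S)-2,7-dimethyl-2-{2-[(5R,6S)-2,2,7,7-tetramethyl-1,3-dioxaspiro[4.5]decan-6-yl]ethyl}-2H-chromen-5-ol | Cc1cc(O)c2c(c1)O[C@@](C)(CC[C@H]1C(C)(C)CCC[C@]13COC(C)(C)O3)C=C2
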